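## Structural features

The target is a resveratrol trimer made of two 2-aryl-2,3-dihydrobenzofurans joined by one bond. Dihydrobenzofuran 1 (O1, C2, C3, fused to ring A) is attached through C3 to C5' of ring B, the benzo ring of dihydrobenzofuran 2 (O1', C2', C3'). Each heterocycle holds two adjacent stereocentres with trans aryl groups, C2/C3 as (2S,3S) and C2'/C3' as (2R,3R). The two pairs lie on opposite sides of ring B and have opposite local sense, so neither can be used to set the other. Ring A carries a Z-configured 4-hydroxystyryl group at C4, directly beside the crowded C3, and the molecule ends in seven free phenols. The fragile elements are: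
- the Z-stilbene, which can isomerise to E or be protonated to a benzylic cation that electron-rich rings trap;
- the benzylic aryl ether bonds O1–C2 and O1'–C2', which ionise in acid because each carbon bears a 4-oxygenated phenyl ring;
- the doubly benzylic C3–H and C3'–H, which are lost if such a cation eliminates;
- the polyphenol, which oxidises in air under base.

The real difficulty is C3, a triaryl-substituted methine wedged between the 2,6-disubstituted ring A and ring B, whose absolute configuration must be imposed by a reagent. The key step uses the facts that O1 sits ortho to the carbon of ring A that holds C3 and that C2 bears a 4-alkoxyphenyl group. Ring 1 is therefore the adduct of the ring A O–H across a C2=C3 double bond, with the proton going to C3 and the oxygen to the cation-stabilising C2.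

## Logic of the disconnections

**24 to 20 and 22.** The bond between C4 of ring A and the vinyl carbon is cut, together with the O–Si bond that 22 brings in (through 23). The Z-alkene is the most acid- and isomerisation-sensitive element, so it enters last, after every acidic operation and on free phenols, and no deprotection follows it. The gain is that 20 holds no alkene. The demand is a coupling at a hindered C–Cl bond beside C3, with retention of the Z geometry, in the presence of six phenoxides.

**22 to 21.** The C–B bond is cut. This leaves a terminal alkyne; the forward step must add H–B in the anti-Markovnikov sense with Z geometry.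

**20 to 19.** Six O–CH3 bonds are cut. Methyl ethers are the only phenol protection that survives the Lewis acid, strong base and strong Brønsted acid used earlier. They are removed while the C4 position still holds chlorine, so the Lewis acid never meets the stilbene. The demand is that ring opening at O1–C2 or O1'–C2' stays reversible and does not reach C3–H or C3'–H.

**19 to 18.** The O1–C2 bond and the C3–H bond are cut. This removes ring 1 and both of its stereocentres and leaves a flat triarylethylene with a free ortho phenol. The forward step must deliver the proton to one face of C3 and close the ring trans.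

**18 to 5 and 16 (through 17).** The C3–C5' bond is cut. The molecule falls into two halves of similar size, and the alkene arises from the coupling itself. The demand is that palladium inserts into the C–Br bond of 16 and leaves the C–Cl bond of 5 alone, and that the free phenol is tolerated.

**5 to 4 to 3 to 1 and 2.** The C=N bond, the O–CH3 bond ortho to the carbonyl and the aryl–C(O) bond are cut in turn. The demands are acylation of 1 ortho to chlorine and para to a methoxy group, not between the two methoxy groups, and demethylation only at the chelated ortho position.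

**16 to 15 to 13 (through 14).** First the C2' configuration is changed (16 is the C2' epimer of 15), then the C2'–C3' bond is cut. Ring 2 and both stereocentres then come from an achiral diaryl ketone hydrazone that carries a benzylic ether. The demands are catalyst control of C3' in a carbene C–H insertion, and correction of C2' from cis to trans without touching C3'.

**13 to 12 to 11 to 8 and 9 (through 10), and 8 to 6 and 7.** The C=N bond, the ketone oxidation level, the aryl–C(carbinol) bond and the O–CH2 bond are cut. This ends at three catalogue compounds; the forward steps are routine.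

## Other disconnections considered

**Alternative 1:** The cut runs through ring B itself. Breaking C3a'–C7a' and C6'–C7' turns dihydrobenzofuran 2 into an open-chain furyl ynol ether, 4-bromo-2-[(1S,2R)-1-(3,5-dimethoxyphenyl)-2-(ethynyloxy)-2-(4-methoxyphenyl)ethyl]furan A2.
- Forward key step: a cationic phosphine complex of monovalent gold would activate the alkyne of A2. Furan C2 would add to the oxygen-bearing alkyne carbon, the opened furan would reclose on the alkyne terminus, and the furan oxygen would end as the C7' hydroxyl. The product would be (2R,3R)-5-bromo-3-(3,5-dimethoxyphenyl)-2-(4-methoxyphenyl)-2,3-dihydro-1-benzofuran-7-ol A1; O-methylation of A1 would give 16.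
- In its favour: two rings and two C–C bonds form in one atom-economic step, the bromine and the C7' oxygen are placed without any regiochemical choice, and the medium is close to neutral.
- Against it here: the step creates no stereocentre, so C2' and C3' must already be present with absolute control in an acyclic 1,2-diaryl-2-furylethanol. The ynol ether of a secondary 4-methoxybenzylic alcohol is prone to lose ketene or to ionise at C2'. The usual ynol ether preparations use alkyllithium bases, which would attack the furyl bromide. The plan also covers only 16, so steps 10 to 14 would still be needed.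
- Comparison: structurally it is the more ambitious step, since it makes an arene ring where step 11 closes one C–O bond. Mechanistically it is about as unexplored on this substrate class as step 11. Its mildness toward the benzylic ethers is a point on which it is the better. In step count it saves nothing, because A2 needs an asymmetric synthesis about as long as steps 4 to 9, and it leaves C3 unsolved.

**Alternative 2:** Both bonds that flank the former alkene are cut at once, C3–C5' and C2–aryl. The pieces are:
- the ring A alkenylboronate 2-{(E)-2-[2-chloro-4-methoxy-6-(methoxymethoxy)phenyl]ethenyl}-4,4,5,5-tetramethyl-1,3,2-dioxaborolane A4;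
- 4-methoxyphenyllithium A5;
- the ring B triflate (2R,3R)-3-(3,5-dimethoxyphenyl)-7-methoxy-2-(4-methoxyphenyl)-2,3-dihydro-1-benzofuran-5-yl trifluoromethanesulfonate A6.

- Forward key step: A5 would add to boron of A4, and Pd(OAc)2 with a chiral ferrocenyl bisphosphine would couple the ate complex with A6. The arylpalladium species binds the alkene, the anisyl group shifts from boron to C2 anti to palladium, and reductive elimination bonds ring B to C3. The product would be the boronate 2-[(1R,2S)-2-[2-chloro-4-methoxy-6-(methoxymethoxy)phenyl]-2-[(2R,3R)-3-(3,5-dimethoxyphenyl)-7-methoxy-2-(4-methoxyphenyl)-2,3-dihydro-1-benzofuran-5-yl]-1-(4-methoxyphenyl)ethyl]-4,4,5,5-tetramethyl-1,3,2-dioxaborolane A3. Oxidation of the C–B bond, removal of the methoxymethyl group and closure at C2 would then lead to 19.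
- In its favour: it is a convergent three-component step in a known reaction class (conjunctive cross-coupling). C3 is fixed in a C–C bond-forming event, not by a protonation, and no strong acid is needed at the stereo-determining stage.
- Against it here: a β-aryl alkenylboronate with a 2,6-disubstituted aryl group is a demanding substrate, because direct Suzuki coupling of the ate complex and β-hydride elimination would compete. The catalyst must work with or against the chirality already in A6. A6 requires a ring B with a C5' oxygen, where the chosen route needs only a bromide. Three more operations follow the key step, and the last is a closure at a 4-methoxybenzylic carbinol, which should ionise and give the trans ring whatever its configuration, so the C2 configuration bought in the key step is largely redundant.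
- Comparison: on precedent Alternative 2 is the better, since its key step belongs to a known class and step 11 does not. On structure both address the same C2–C3 unit, Alternative 2 through two C–C bonds and the chosen plan through one C–O bond on an alkene supplied by the Barluenga coupling. On step economy the chosen plan is shorter, with no step between the stereo-defining event and 19 where Alternative 2 has three, and with a simpler ring B partner.

**Alternative 3:** The cut is the C3'–C3a' bond of dihydrobenzofuran 2, which is re-formed by a 1,2-shift of ring B. The precursor is the flavanone 4-[(2R)-6-bromo-8-methoxy-4-oxochroman-2-yl]phenyl methanesulfonate A8.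
- Forward key step: PhI(OAc)2 and H2SO4 in trimethyl orthoformate would convert A8, through its enol ether, into an α-iodanyl ketal. Ring B migrates from the ketal carbon to the neighbouring carbon as the iodane leaves. The ring-contracted product would be methyl (2R,3R)-5-bromo-7-methoxy-2-[4-(methanesulfonyloxy)phenyl]-2,3-dihydro-1-benzofuran-3-carboxylate A7.
- In its favour: the oxidative ring contraction of flavanones is a known reaction. One stereocentre in A8, accessible by asymmetric conjugate addition to a chromone or asymmetric oxa-Michael closure, is relayed to C3', and the trans arrangement arises directly. The mesylate tempers the 2-aryl group so that ring B migrates and not that aryl group.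
- Against it here: A7 carries an ester where 3,5-dimethoxyphenyl is needed. Hydrolysis, activation and a decarboxylative arylation at C3' would be required, with trans selectivity plausible but resting on substrate control, and then the mesylate must be exchanged for a methyl ether. Flavanones can racemise by retro-oxa-Michael opening in acid, so the enantiopurity of A8 is at risk in H2SO4. Only 16 is covered.
- Comparison: on mechanism the key step is better precedented than step 11. It also gives the trans ring at once, where steps 8 and 9 pass through the cis isomer; both are points on which it is the better. On structure it solves ring 2 only and leaves C3 open. On step economy it is longer, since about five further steps separate A7 from 16, against six steps in all for 16 in the chosen plan.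

Key step: step 11

Remark on the structures: re-derivation from the target shows that 18 and 19 need no correction. Ring 1 is (2S,3S), ring 2 is (2R,3R) and the styryl group is Z. Compound 18 is drawn as the E isomer, but its geometry is erased in step 11.

Assumption on catalyst handedness: Rh2(R-PTAD)4 (step 8) is written for the sense of induction expected by analogy. If the sense proves opposite, the mirror-image catalyst is taken and nothing else changes. For the acid (step 11), the enantiomer that gives 19 is chosen by trial.

Assumption on supply: 2 and 21 are treated as catalogue compounds.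

Design changes relative to a Suzuki-then-demethylation endgame: the demethylation (step 12) is placed before the Suzuki coupling (step 14), so that BBr3 never meets the Z-stilbene. The chlorine is kept as the C4 substituent of 18 because it survives the Barluenga coupling, is inert to acid, and keeps a second protonatable alkene out of step 11.

## Route

Step 1
Reactants: 1 1-chloro-3,5-dimethoxybenzene; 2 (4-methoxyphenyl)acetyl chloride
Product: 3 1-(2-chloro-4,6-dimethoxyphenyl)-2-(4-methoxyphenyl)ethan-1-one
Conditions: AlCl3 (1.2 equiv), CH2Cl2, 0 °C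
Reagents that add atoms: none
Why: Friedel–Crafts acylation; the acylium ion should attack the position para to one methoxy group and ortho to the other (next to chlorine), since the position between the two methoxy groups is more hindered and lacks a para donor.

Step 2
Reactants: 3 1-(2-chloro-4,6-dimethoxyphenyl)-2-(4-methoxyphenyl)ethan-1-one
Product: 4 1-(2-chloro-6-hydroxy-4-methoxyphenyl)-2-(4-methoxyphenyl)ethan-1-one
Conditions: BCl3 (1.3 equiv), CH2Cl2, −78 °C → 0 °C; H2O
Reagents that add atoms: none
Why: chelation-controlled Lewis acid demethylation; BCl3 bound to the carbonyl oxygen cleaves only the ortho methyl ether through a six-membered chelate, so the para methoxy group, the anisyl ether and the aryl chloride should stay intact.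

Step 3
Reactants: 4 1-(2-chloro-6-hydroxy-4-methoxyphenyl)-2-(4-methoxyphenyl)ethan-1-one
Product: 5 N'-[1-(2-chloro-6-hydroxy-4-methoxyphenyl)-2-(4-methoxyphenyl)ethylidene]-4-methylbenzenesulfonohydrazide
Conditions: TsNHNH2 (1.3 equiv), TsOH (5 mol %), EtOH, 80 °C, 4 Å MS
Reagents that add atoms: 4-methylbenzenesulfonohydrazide, Cc1ccc(cc1)S(=O)(=O)NN
Why: acid-catalysed condensation of a ketone with a sulfonyl hydrazide to the N-tosylhydrazone; the 2,6-disubstituted ketone is hindered, so heat, acid and removal of water are used to drive it.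

Step 4
Reactants: 6 5-bromo-2-hydroxy-3-methoxybenzaldehyde; 7 1-(chloromethyl)-4-methoxybenzene
Product: 8 5-bromo-3-methoxy-2-[(4-methoxybenzyl)oxy]benzaldehyde
Conditions: K2CO3, DMF, 60 °C
Reagents that add atoms: none
Why: Williamson ether synthesis on the phenoxide; the benzylic CH2 introduced here is the future C2'.

Step 5
Reactants: 8 5-bromo-3-methoxy-2-[(4-methoxybenzyl)oxy]benzaldehyde; 9 1-bromo-3,5-dimethoxybenzene
Product: 11 {5-bromo-3-methoxy-2-[(4-methoxybenzyl)oxy]phenyl}(3,5-dimethoxyphenyl)methanol (racemic), via 3,5-dimethoxyphenylmagnesium bromide 10 (not isolated)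
Conditions: 9, Mg, THF, 45 °C; then 8, THF, 0 °C → 25 °C; aq. NH4Cl
Reagents that add atoms: none
Why: Grignard addition to an aldehyde; the aryl bromide of 8 does not exchange with an arylmagnesium bromide at this temperature, and the carbinol stereocentre is removed in step 6.

Step 6
Reactants: 11 {5-bromo-3-methoxy-2-[(4-methoxybenzyl)oxy]phenyl}(3,5-dimethoxyphenyl)methanol
Product: 12 {5-bromo-3-methoxy-2-[(4-methoxybenzyl)oxy]phenyl}(3,5-dimethoxyphenyl)methanone
Conditions: Dess–Martin periodinane (1.2 equiv), CH2Cl2, 25 °C
Reagents that add atoms: none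
Why: Dess–Martin oxidation of a diaryl carbinol to the benzophenone under conditions that leave the 4-methoxybenzyl ether untouched.

Step 7
Reactants: 12 {5-bromo-3-methoxy-2-[(4-methoxybenzyl)oxy]phenyl}(3,5-dimethoxyphenyl)methanone
Product: 13 {5-bromo-3-methoxy-2-[(4-methoxybenzyl)oxy]phenyl}(3,5-dimethoxyphenyl)methanone hydrazone (E/Z mixture)
Conditions: N2H4·H2O (10 equiv), AcOH (cat.), EtOH, 80 °C
Reagents that add atoms: hydrazine (used as the hydrate), NN
Why: hydrazone formation; the large excess of hydrazine suppresses azine formation, and both hydrazone isomers give the same diazo compound in step 8.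

Step 8
Reactants: 13 {5-bromo-3-methoxy-2-[(4-methoxybenzyl)oxy]phenyl}(3,5-dimethoxyphenyl)methanone hydrazone
Product: 15 (2S,3R)-5-bromo-3-(3,5-dimethoxyphenyl)-7-methoxy-2-(4-methoxyphenyl)-2,3-dihydro-1-benzofuran (cis), via diazo compound 14 (not isolated)
Conditions: MnO2 (8 equiv), CH2Cl2, 0 °C, filtration; then Rh2(R-PTAD)4 (1 mol %), CH2Cl2, 0 °C
Reagents that add atoms: none
Why: hydrazone oxidation to a diaryl diazo compound, then enantioselective intramolecular carbene C–H insertion. The dirhodium carbene inserts into the activated benzylic C–H of the 4-methoxybenzyl ether through a five-membered transition state; the chiral carboxylate ligands set C3', and the concerted insertion places the two aryl groups cis.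

Step 9
Reactants: 15 (2S,3R)-5-bromo-3-(3,5-dimethoxyphenyl)-7-methoxy-2-(4-methoxyphenyl)-2,3-dihydro-1-benzofuran
Product: 16 (2R,3R)-5-bromo-3-(3,5-dimethoxyphenyl)-7-methoxy-2-(4-methoxyphenyl)-2,3-dihydro-1-benzofuran (trans)
Conditions: CF3CO2H/CH2Cl2 (1:4), 0 °C → 25 °C
Reagents that add atoms: none
Why: acid-mediated epimerisation; the O1'–C2' bond ionises reversibly to the 4-methoxybenzylic cation and recloses to the more stable trans ring, which inverts C2' only and leaves the catalyst-set C3' untouched.

Step 10
Reactants: 5 N'-[1-(2-chloro-6-hydroxy-4-methoxyphenyl)-2-(4-methoxyphenyl)ethylidene]-4-methylbenzenesulfonohydrazide; 16 (2R,3R)-5-bromo-3-(3,5-dimethoxyphenyl)-7-methoxy-2-(4-methoxyphenyl)-2,3-dihydro-1-benzofuran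
Product: 18 3-chloro-2-{(E)-1-[(2R,3R)-3-(3,5-dimethoxyphenyl)-7-methoxy-2-(4-methoxyphenyl)-2,3-dihydro-1-benzofuran-5-yl]-2-(4-methoxyphenyl)ethenyl}-5-methoxyphenol, via diazo compound 17 (not isolated)
Conditions: Pd2(dba)3 (2.5 mol %), XPhos (10 mol %), LiOtBu (3.5 equiv), 1,4-dioxane, 90 °C
Reagents that add atoms: none
Why: Barluenga coupling; base turns 5 into diazo compound 17, the arylpalladium bromide from 16 forms a palladium carbene, ring B migrates to the carbene carbon and β-hydride elimination from the CH2 group gives the triarylethylene. Zerovalent palladium should insert into the C–Br bond of 16 well before the hindered, electron-rich C–Cl bond of ring A, and the excess base keeps the phenol as its lithium phenoxide. An E/Z mixture is acceptable because step 11 erases the geometry.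

Step 11
Reactants: 18 3-chloro-2-{(E)-1-[(2R,3R)-3-(3,5-dimethoxyphenyl)-7-methoxy-2-(4-methoxyphenyl)-2,3-dihydro-1-benzofuran-5-yl]-2-(4-methoxyphenyl)ethenyl}-5-methoxyphenol
Product: 19 (2R,3R)-5-[(2S,3S)-4-chloro-6-methoxy-2-(4-methoxyphenyl)-2,3-dihydro-1-benzofuran-3-yl]-3-(3,5-dimethoxyphenyl)-7-methoxy-2-(4-methoxyphenyl)-2,3-dihydro-1-benzofuran
Conditions: IDPi (BINOL-derived imidodiphosphorimidate with 3,3'-aryl groups and N-triflyl groups, 5 mol %; enantiomer chosen for the C3 configuration of 19), CHCl3, 4 Å MS, −20 °C → 0 °C, 0.02 M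
Reagents that add atoms: none
Why: Proposed new method: the confined acid protonates the electron-rich C2=C3 bond at C3, which gives a C2 benzylic cation stabilised by its 4-methoxyphenyl group and paired with the chiral imidodiphosphorimidate anion; the ring A phenol oxygen then bonds to C2 (O1–C2) and returns its proton to the anion. The closest known reaction types are the chiral Brønsted acid catalysed intramolecular hydroalkoxylation of alkenes and the acid-induced cyclisation of 2-hydroxystilbenes to 2-aryl-2,3-dihydrobenzofurans; their combination on a triarylethylene is new. The dihydrofuran ring closes in a formal 5-endo-trig mode, which is feasible because the electrophile is a free cation and not a π bond with a fixed trajectory of attack. C3 is set by the catalyst, through the face to which the proton is delivered (or, if protonation is reversible, through the ion pair that closes faster); C2 is set by the substrate, the anisyl group taking the side away from ring B, and reversible ionisation of O1–C2 can correct C2 without touching C3. The selectivity needed is protonation at C3 and not at C2: protonation at C2 gives a diaryl cation that has no ring closure open to it and only returns the alkene, which also interconverts the E and Z isomers of 18 so that both funnel into 19. The chlorine keeps ring A twisted out of conjugation with C3 and keeps a second, more easily protonated stilbene out of the flask, and the distant stereocentres of ring 2 should have little influence, so catalyst control is expected to dominate. The reaction is run cold and dilute and stopped at full conversion, because long exposure could reopen either ring at its benzylic C–O bond.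

Step 12
Reactants: 19 (2R,3R)-5-[(2S,3S)-4-chloro-6-methoxy-2-(4-methoxyphenyl)-2,3-dihydro-1-benzofuran-3-yl]-3-(3,5-dimethoxyphenyl)-7-methoxy-2-(4-methoxyphenyl)-2,3-dihydro-1-benzofuran
Product: 20 5-[(2R,3R)-5-[(2S,3S)-4-chloro-6-hydroxy-2-(4-hydroxyphenyl)-2,3-dihydro-1-benzofuran-3-yl]-7-hydroxy-2-(4-hydroxyphenyl)-2,3-dihydro-1-benzofuran-3-yl]benzene-1,3-diol
Conditions: BBr3 (12 equiv), CH2Cl2, −78 °C → 0 °C; MeOH, then H2O
Reagents that add atoms: none
Why: Lewis acid cleavage of aryl methyl ethers (boron–oxygen adduct, then bromide attack at methyl); no alkene is present at this stage and the aryl chloride is inert. Any benzylic C–O bond that opens should reclose to the trans ring on work-up without involving C3 or C3'.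

Step 13
Reactants: 21 tert-butyl(4-ethynylphenoxy)dimethylsilane
Product: 22 tert-butyldimethyl{4-[(Z)-2-(4,4,5,5-tetramethyl-1,3,2-dioxaborolan-2-yl)ethenyl]phenoxy}silane
Conditions: [Rh(cod)Cl]2 (1.5 mol %), P(iPr)3 (6 mol %), Et3N, pinacolborane (1.0 equiv), 21 (1.2 equiv), cyclohexane, 25 °C
Reagents that add atoms: pinacolborane, CC1(C)OBOC1(C)C
Why: rhodium-catalysed trans-hydroboration of a terminal alkyne; a rhodium vinylidene formed by 1,2-hydrogen shift leads to anti-Markovnikov addition with boron and the aryl group cis, which fixes the Z geometry.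

Step 14
Reactants: 20 5-[(2R,3R)-5-[(2S,3S)-4-chloro-6-hydroxy-2-(4-hydroxyphenyl)-2,3-dihydro-1-benzofuran-3-yl]-7-hydroxy-2-(4-hydroxyphenyl)-2,3-dihydro-1-benzofuran-3-yl]benzene-1,3-diol; 22 tert-butyldimethyl{4-[(Z)-2-(4,4,5,5-tetramethyl-1,3,2-dioxaborolan-2-yl)ethenyl]phenoxy}silane
Product: 24 5-[(2R,3R)-7-hydroxy-5-{(2S,3S)-6-hydroxy-2-(4-hydroxyphenyl)-4-[(Z)-2-(4-hydroxyphenyl)ethenyl]-2,3-dihydro-1-benzofuran-3-yl}-2-(4-hydroxyphenyl)-2,3-dihydro-1-benzofuran-3-yl]benzene-1,3-diol, via silyl ether 23 (not isolated)
Conditions: Pd(OAc)2 (5 mol %), SPhos (10 mol %), K3PO4 (10 equiv), THF/H2O, 65 °C, degassed, dark, continued until the silyl ether is hydrolysed; work-up at pH 6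
Reagents that add atoms: none
Why: Suzuki–Miyaura coupling with retention of alkene geometry, since transmetalation and reductive elimination are stereoretentive. The C4 chloride is meta to both oxygens of ring A, so the phenoxide should not block oxidative addition by the SPhos-ligated palladium. The aqueous phosphate then hydrolyses the aryl silyl ether of 23 in the same flask, so no acid or Lewis acid touches the Z-stilbene.

## Compound list

1 | 1-chloro-3,5-dimethoxybenzene | COc1cc(Cl)cc(OC)c1 | starting material
2 | (4-methoxyphenyl)acetyl chloride | COc1ccc(CC(=O)Cl)cc1 | starting material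
3 | 1-(2-chloro-4,6-dimethoxyphenyl)-2-(4-methoxyphenyl)ethan-1-one | COc1ccc(CC(=O)c2c(Cl)cc(OC)cc2OC)cc1 | intermediate
4 | 1-(2-chloro-6-hydroxy-4-methoxyphenyl)-2-(4-methoxyphenyl)ethan-1-one | COc1ccc(CC(=O)c2c(Cl)cc(OC)cc2O)cc1 | intermediate
5 | N'-[1-(2-chloro-6-hydroxy-4-methoxyphenyl)-2-(4-methoxyphenyl)ethylidene]-4-methylbenzenesulfonohydrazide | COc1ccc(CC(=NNS(=O)(=O)c2ccc(C)cc2)c2c(Cl)cc(OC)cc2O)cc1 | intermediate
6 | 5-bromo-2-hydroxy-3-methoxybenzaldehyde | COc1cc(Br)cc(C=O)c1O | starting material
7 | 1-(chloromethyl)-4-methoxybenzene | COc1ccc(CCl)cc1 | starting material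
8 | 5-bromo-3-methoxy-2-[(4-methoxybenzyl)oxy]benzaldehyde | COc1ccc(COc2c(C=O)cc(Br)cc2OC)cc1 | intermediate
9 | 1-bromo-3,5-dimethoxybenzene | COc1cc(Br)cc(OC)c1 | starting material
10 | 3,5-dimethoxyphenylmagnesium bromide | COc1cc([Mg]Br)cc(OC)c1 | intermediate
11 | {5-bromo-3-methoxy-2-[(4-methoxybenzyl)oxy]phenyl}(3,5-dimethoxyphenyl)methanol (racemic) | COc1ccc(COc2c(C(O)c3cc(OC)cc(OC)c3)cc(Br)cc2OC)cc1 | intermediate
12 | {5-bromo-3-methoxy-2-[(4-methoxybenzyl)oxy]phenyl}(3,5-dimethoxyphenyl)methanone | COc1ccc(COc2c(C(=O)c3cc(OC)cc(OC)c3)cc(Br)cc2OC)cc1 | intermediate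
13 | {5-bromo-3-methoxy-2-[(4-methoxybenzyl)oxy]phenyl}(3,5-dimethoxyphenyl)methanone hydrazone | COc1ccc(COc2c(C(=NN)c3cc(OC)cc(OC)c3)cc(Br)cc2OC)cc1 | intermediate
14 | 5-bromo-1-[diazo(3,5-dimethoxyphenyl)methyl]-3-methoxy-2-[(4-methoxybenzyl)oxy]benzene | COc1ccc(COc2c(C(=[N+]=[N-])c3cc(OC)cc(OC)c3)cc(Br)cc2OC)cc1 | intermediate
15 | (2S,3R)-5-bromo-3-(3,5-dimethoxyphenyl)-7-methoxy-2-(4-methoxyphenyl)-2,3-dihydro-1-benzofuran (cis) | Brc1cc(OC)c2c(c1)[C@@H](c1cc(OC)cc(OC)c1)[C@@H](c1ccc(OC)cc1)O2 | intermediate
16 | (2R,3R)-5-bromo-3-(3,5-dimethoxyphenyl)-7-methoxy-2-(4-methoxyphenyl)-2,3-dihydro-1-benzofuran (trans) | Brc1cc(OC)c2c(c1)[C@@H](c1cc(OC)cc(OC)c1)[C@H](c1ccc(OC)cc1)O2 | intermediate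
17 | 3-chloro-2-[1-diazo-2-(4-methoxyphenyl)ethyl]-5-methoxyphenol (present as its lithium phenoxide) | COc1ccc(CC(=[N+]=[N-])c2c(Cl)cc(OC)cc2O)cc1 | intermediate
18 | 3-chloro-2-{(E)-1-[(2R,3R)-3-(3,5-dimethoxyphenyl)-7-methoxy-2-(4-methoxyphenyl)-2,3-dihydro-1-benzofuran-5-yl]-2-(4-methoxyphenyl)ethenyl}-5-methoxyphenol | COc1cc(O)c(c(Cl)c1)/C(c1cc(OC)c2c(c1)[C@@H](c1cc(OC)cc(OC)c1)[C@H](c1ccc(OC)cc1)O2)=C/c1ccc(OC)cc1 | intermediate
19 | (2R,3R)-5-[(2S,3S)-4-chloro-6-methoxy-2-(4-methoxyphenyl)-2,3-dihydro-1-benzofuran-3-yl]-3-(3,5-dimethoxyphenyl)-7-methoxy-2-(4-methoxyphenyl)-2,3-dihydro-1-benzofuran | Clc1cc(OC)cc2c1[C@H](c1cc(OC)c3c(c1)[C@@H](c1cc(OC)cc(OC)c1)[C@H](c1ccc(OC)cc1)O3)[C@@H](c1ccc(OC)cc1)O2 | intermediate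
20 | 5-[(2R,3R)-5-[(2S,3S)-4-chloro-6-hydroxy-2-(4-hydroxyphenyl)-2,3-dihydro-1-benzofuran-3-yl]-7-hydroxy-2-(4-hydroxyphenyl)-2,3-dihydro-1-benzofuran-3-yl]benzene-1,3-diol | Clc1cc(O)cc2c1[C@H](c1cc(O)c3c(c1)[C@@H](c1cc(O)cc(O)c1)[C@H](c1ccc(O)cc1)O3)[C@@H](c1ccc(O)cc1)O2 | intermediate
21 | tert-butyl(4-ethynylphenoxy)dimethylsilane | C#Cc1ccc(O[Si](C)(C)C(C)(C)C)cc1 | starting material
22 | tert-butyldimethyl{4-[(Z)-2-(4,4,5,5-tetramethyl-1,3,2-dioxaborolan-2-yl)ethenyl]phenoxy}silane | CC(C)(C)[Si](C)(C)Oc1ccc(/C=C\B2OC(C)(C)C(C)(C)O2)cc1 | intermediate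
23 | 5-[(2R,3R)-5-{(2S,3S)-4-[(Z)-2-{4-[(tert-butyldimethylsilyl)oxy]phenyl}ethenyl]-6-hydroxy-2-(4-hydroxyphenyl)-2,3-dihydro-1-benzofuran-3-yl}-7-hydroxy-2-(4-hydroxyphenyl)-2,3-dihydro-1-benzofuran-3-yl]benzene-1,3-diol | CC(C)(C)[Si](C)(C)Oc1ccc(/C=C\c2cc(O)cc3c2[C@H](c2cc(O)c4c(c2)[C@@H](c2cc(O)cc(O)c2)[C@H](c2ccc(O)cc2)O4)[C@@H](c2ccc(O)cc2)O3)cc1 | intermediate
24 | 5-[(2R,3R)-7-hydroxy-5-{(2S,3S)-6-hydroxy-2-(4-hydroxyphenyl)-4-[(Z)-2-(4-hydroxyphenyl)ethenyl]-2,3-dihydro-1-benzofuran-3-yl}-2-(4-hydroxyphenyl)-2,3-dihydro-1-benzofuran-3-yl]benzene-1,3-diol (CNP0172909.2) | Oc1ccc(/C=C\c2cc(O)cc3c2[C@H](c2cc(O)c4c(c2)[C@@H](c2cc(O)cc(O)c2)[C@H](c2ccc(O)cc2)O4)[C@@H](c2ccc(O)cc2)O3)cc1 | target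

## Step count and least certain steps

Total step count: 14. Longest linear sequence: 10 steps (steps 4 to 12 and step 14, starting from 6).

**Step 11 (key step, new method).** Three processes could defeat it. Protonation at C2 could dominate, and the resulting diaryl cation could be consumed by intermolecular Friedel–Crafts alkylation and not return to the alkene. Facial discrimination at C3 could be poor, because the hindered triarylethylene may sit badly in the confined acid. Ring 2 could reopen at O1'–C2' and lose C3'–H, which would erode C3'. The fallback uses known chemistry and gives up catalyst control. It sets out from 18: a catalytic achiral strong acid (CF3SO3H, CH2Cl2, −40 °C) closes ring 1 by the known acid-induced cyclisation of 2-hydroxystilbenes. Because ring 2 is already a single enantiomer, the outcome would be 19 together with its ring 1 diastereomer, (2R,3R)-5-[(2R,3R)-4-chloro-6-methoxy-2-(4-methoxyphenyl)-2,3-dihydro-1-benzofuran-3-yl]-3-(3,5-dimethoxyphenyl)-7-methoxy-2-(4-methoxyphenyl)-2,3-dihydro-1-benzofuran F1. These are separable by chromatography, and the route is rejoined at 19.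

**Step 10.** The free ortho phenoxide could divert the diazo compound or the palladium carbene (1,2-hydrogen shift to a stilbene, azine formation). The hindered hydrazone could react slowly, and palladium could insert into the ring A C–Cl bond once 16 is used up. The fallback masks the phenol and so changes the substrate class to an ordinary aryl ketone hydrazone. It sets out from 4:
- chloromethyl methyl ether and iPr2NEt give 1-[2-chloro-4-methoxy-6-(methoxymethoxy)phenyl]-2-(4-methoxyphenyl)ethan-1-one F2;
- condensation with TsNHNH2 gives N'-{1-[2-chloro-4-methoxy-6-(methoxymethoxy)phenyl]-2-(4-methoxyphenyl)ethylidene}-4-methylbenzenesulfonohydrazide F3;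
- the same palladium coupling with 16 passes through 1-chloro-2-[1-diazo-2-(4-methoxyphenyl)ethyl]-5-methoxy-3-(methoxymethoxy)benzene F4 (not isolated) and gives (2R,3R)-5-{(E)-1-[2-chloro-4-methoxy-6-(methoxymethoxy)phenyl]-2-(4-methoxyphenyl)ethenyl}-3-(3,5-dimethoxyphenyl)-7-methoxy-2-(4-methoxyphenyl)-2,3-dihydro-1-benzofuran F5;
- dilute HCl in MeOH at 25 °C removes the acetal, and the route is rejoined at 18.

**Step 14.** The Z geometry could be lost through palladium hydride-mediated isomerisation, oxidative addition into the hindered chloride could be slow, and the polyphenoxide could oxidise. The fallback builds the alkene by syn-hydrogenation of an alkyne. It sets out from 20: copper-free Sonogashira coupling with 4-ethynylphenol (PdCl2(MeCN)2, XPhos, Cs2CO3, MeCN, 80 °C) gives 5-[(2R,3R)-7-hydroxy-5-{(2S,3S)-6-hydroxy-2-(4-hydroxyphenyl)-4-[(4-hydroxyphenyl)ethynyl]-2,3-dihydro-1-benzofuran-3-yl}-2-(4-hydroxyphenyl)-2,3-dihydro-1-benzofuran-3-yl]benzene-1,3-diol F6. Semi-hydrogenation over Pd/CaCO3 poisoned with Pb(OAc)2 and quinoline under H2 then rejoins the route at 24.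

**Step 8 (with step 9).** Enantio-induction at C3' could be weak for this ortho-methoxy, bromo-substituted diaryl diazo compound, the diazo compound could dimerise to the azine, and the acid of step 9 could erode C3' through elimination and re-addition. The fallback replaces asymmetric catalysis by resolution. It sets out from 14: Rh2(OAc)4 gives racemic cis product, that is 15 with its enantiomer (2R,3S)-5-bromo-3-(3,5-dimethoxyphenyl)-7-methoxy-2-(4-methoxyphenyl)-2,3-dihydro-1-benzofuran F7. Epimerisation as in step 9 gives 16 with its enantiomer (2S,3S)-5-bromo-3-(3,5-dimethoxyphenyl)-7-methoxy-2-(4-methoxyphenyl)-2,3-dihydro-1-benzofuran F8. Preparative chromatography on a chiral stationary phase rejoins the route at 16.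

**Step 12.** The Lewis acid could open the benzylic C–O bonds, followed by elimination at C3 or C3' or by bromide capture, and demethylation of six ethers could stay incomplete. The fallback replaces the Lewis acid by a nucleophile. It sets out from 19: sodium ethanethiolate in DMF at 130 °C removes the methyl groups by SN2 attack at carbon, without a benzylic cation, and the route is rejoined at 20; no new compound is made (F0).

## Further compounds

F1 | step 11 | (2R,3R)-5-[(2R,3R)-4-chloro-6-methoxy-2-(4-methoxyphenyl)-2,3-dihydro-1-benzofuran-3-yl]-3-(3,5-dimethoxyphenyl)-7-methoxy-2-(4-methoxyphenyl)-2,3-dihydro-1-benzofuran | Clc1cc(OC)cc2c1[C@@H](c1cc(OC)c3c(c1)[C@@H](c1cc(OC)cc(OC)c1)[C@H](c1ccc(OC)cc1)O3)[C@H](c1ccc(OC)cc1)O2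
F2 | step 10 | 1-[2-chloro-4-methoxy-6-(methoxymethoxy)phenyl]-2-(4-methoxyphenyl)ethan-1-one | COCOc1cc(OC)cc(Cl)c1C(=O)Cc1ccc(OC)cc1
F3 | step 10 | N'-{1-[2-chloro-4-methoxy-6-(methoxymethoxy)phenyl]-2-(4-methoxyphenyl)ethylidene}-4-methylbenzenesulfonohydrazide | COCOc1cc(OC)cc(Cl)c1C(Cc1ccc(OC)cc1)=NNS(=O)(=O)c1ccc(C)cc1
F4 | step 10 | 1-chloro-2-[1-diazo-2-(4-methoxyphenyl)ethyl]-5-methoxy-3-(methoxymethoxy)benzene | COCOc1cc(OC)cc(Cl)c1C(=[N+]=[N-])Cc1ccc(OC)cc1
F5 | step 10 | (2R,3R)-5-{(E)-1-[2-chloro-4-methoxy-6-(methoxymethoxy)phenyl]-2-(4-methoxyphenyl)ethenyl}-3-(3,5-dimethoxyphenyl)-7-methoxy-2-(4-methoxyphenyl)-2,3-dihydro-1-benzofuran | COCOc1cc(OC)cc(Cl)c1/C(c1cc(OC)c2c(c1)[C@@H](c1cc(OC)cc(OC)c1)[C@H](c1ccc(OC)cc1)O2)=C/c1ccc(OC)cc1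
F6 | step 14 | 5-[(2R,3R)-7-hydroxy-5-{(2S,3S)-6-hydroxy-2-(4-hydroxyphenyl)-4-[(4-hydroxyphenyl)ethynyl]-2,3-dihydro-1-benzofuran-3-yl}-2-(4-hydroxyphenyl)-2,3-dihydro-1-benzofuran-3-yl]benzene-1,3-diol | Oc1ccc(C#Cc2cc(O)cc3c2[C@H](c2cc(O)c4c(c2)[C@@H](c2cc(O)cc(O)c2)[C@H](c2ccc(O)cc2)O4)[C@@H](c2ccc(O)cc2)O3)cc1
F7 | step 8 | (2R,3S)-5-bromo-3-(3,5-dimethoxyphenyl)-7-methoxy-2-(4-methoxyphenyl)-2,3-dihydro-1-benzofuran | Brc1cc(OC)c2c(c1)[C@H](c1cc(OC)cc(OC)c1)[C@H](c1ccc(OC)cc1)O2
F8 | step 8 | (2S,3S)-5-bromo-3-(3,5-dimethoxyphenyl)-7-methoxy-2-(4-methoxyphenyl)-2,3-dihydro-1-benzofuran | Brc1cc(OC)c2c(c1)[C@H](c1cc(OC)cc(OC)c1)[C@@H](c1ccc(OC)cc1)O2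
F0 | step 12 | none | none
A1 | alternative 1 | (2R,3R)-5-bromo-3-(3,5-dimethoxyphenyl)-2-(4-methoxyphenyl)-2,3-dihydro-1-benzofuran-7-ol | Brc1cc(O)c2c(c1)[C@@H](c1cc(OC)cc(OC)c1)[C@H](c1ccc(OC)cc1)O2
A2 | alternative 1 | 4-bromo-2-[(1S,2R)-1-(3,5-dimethoxyphenyl)-2-(ethynyloxy)-2-(4-methoxyphenyl)ethyl]furan | C#CO[C@@H](c1ccc(OC)cc1)[C@H](c1cc(OC)cc(OC)c1)c1cc(Br)co1
A3 | alternative 2 | 2-[(1R,2S)-2-[2-chloro-4-methoxy-6-(methoxymethoxy)phenyl]-2-[(2R,3R)-3-(3,5-dimethoxyphenyl)-7-methoxy-2-(4-methoxyphenyl)-2,3-dihydro-1-benzofuran-5-yl]-1-(4-methoxyphenyl)ethyl]-4,4,5,5-tetramethyl-1,3,2-dioxaborolane | COCOc1cc(OC)cc(Cl)c1[C@H](c1cc(OC)c2c(c1)[C@@H](c1cc(OC)cc(OC)c1)[C@H](c1ccc(OC)cc1)O2)[C@H](c1ccc(OC)cc1)B1OC(C)(C)C(C)(C)O1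
A4 | alternative 2 | 2-{(E)-2-[2-chloro-4-methoxy-6-(methoxymethoxy)phenyl]ethenyl}-4,4,5,5-tetramethyl-1,3,2-dioxaborolane | COCOc1cc(OC)cc(Cl)c1/C=C/B1OC(C)(C)C(C)(C)O1
A5 | alternative 2 | 4-methoxyphenyllithium | [Li]c1ccc(OC)cc1
A6 | alternative 2 | (2R,3R)-3-(3,5-dimethoxyphenyl)-7-methoxy-2-(4-methoxyphenyl)-2,3-dihydro-1-benzofuran-5-yl trifluoromethanesulfonate | O=S(=O)(Oc1cc(OC)c2c(c1)[C@@H](c1cc(OC)cc(OC)c1)[C@H](c1ccc(OC)cc1)O2)C(F)(F)F
A7 | alternative 3 | methyl (2R,3R)-5-bromo-7-methoxy-2-[4-(methanesulfonyloxy)phenyl]-2,3-dihydro-1-benzofuran-3-carboxylate | Brc1cc(OC)c2c(c1)[C@@H](C(=O)OC)[C@H](c1ccc(OS(C)(=O)=O)cc1)O2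
A8 | alternative 3 | 4-[(2R)-6-bromo-8-methoxy-4-oxochroman-2-yl]phenyl methanesulfonate | O=C1C[C@H](c2ccc(OS(C)(=O)=O)cc2)Oc2c(OC)cc(Br)cc12
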